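Remark on the chemistry: atoms carry labdane locants throughout (ring A = C1–C5 and C10; ring B = C5–C10; C11–C12 = chain; C13–C16 = butenolide; C17 = carbon on C8). β is the face of the C10 methyl group, α the other face.
Assumption: the commercial half ester of itaconic acid is the 4-methyl ester with the free conjugated acid (compound 3).

## Analysis of the target

The target 25 is a C20 labdane-type butenolide: a cis-fused decalin whose C9 carries a two-carbon chain (C11, C12) ending in a 4-substituted furan-2(5H)-one (C13–C16, carbonyl at C15). Ring A holds the gem-dimethyl carbon C4 and a secondary alcohol at C2. Ring B holds a secondary alcohol at C6, a methylene at C7 and a tetrasubstituted C8=C9 alkene whose C8 bears the hydroxymethyl carbon C17. There are four stereocentres, C2 (S), C5 (R), C6 (S) and C10 (S). H5 and the C10 methyl lie on the β face (cis fusion), and both hydroxyls lie on the α face, C2–O being 1,3-cis to the C10–C9 bond across ring A. The sensitive groups are the butenolide (base, hydride, nucleophiles), the primary allylic alcohol on a fully substituted alkene, and, at the ketone stage, a β,γ-unsaturated carbonyl that can slip into conjugation. The difficulty lies in the crowded C4–C5–C10 array with a cis fusion, in an alkene with three different carbon substituents whose two allylic CH2 groups (C11, C17) must be told apart, and in the remote relation of C2 to C10. The strategy rests on ring B: C6 (carbinol, a masked ketone), C7 (CH2) and C8=C9 make up a cyclohex-3-enone, the product of inserting CO into a vinylcyclopropane C5–C9–C10 that carries C8=C7 on C9. A cyclopropane on ring A can only be cis-fused, and the C2 oxygen sits on the face from which C9 must arrive, so an ester C2–O–C11(=O)–C9 can deliver it.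

## Retrosynthetic reasoning

Target 25 is traced back to its tris-silyl ether 24, so that the three hydroxyls are released together in the last step under non-basic conditions that spare the butenolide.

The butenolide of 24 is traced to the 3-substituted furan 20 through hydroxybutenolide 22. The furan survives organometallic coupling, and photooxygenation with a hindered base puts the carbonyl on the unhindered α-carbon (C15); hydride then turns the hemiacetal carbon into the C16 methylene.

The C11–C12 bond of 20 is cut between the allylic bromide 16 and the furylmethyl Grignard reagent 19, made from chloride 18 and alcohol 17. C11 is primary and allylic, and the SN2′ terminus C8 is fully substituted, so the coupling can only give the linear product.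

Bromide 16 comes from triol 14 through bromo diol 15. The pair C2–OH/C11–OH of 14 is the reduced form of a δ-lactone, so C11 is carried as a carboxyl carbon and the C2 oxygen is tied up until ring B exists. The C6 carbinol is taken back to the ketone 12 through 13; the reduction is placed before the lactone is opened because the bridged lactone fixes the shape of the molecule.

Ketone 12 is cut at C5–C6 and C6–C7, which removes carbon monoxide 11 and leaves the lactone-bridged vinylcyclopropane 10. This is the key disconnection. The forward step must open the C9–C5 bond (not C9–C10), keep the configuration of C5, and leave the new C8=C9 bond where the target has it.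

The cyclopropane of 10 is cut at C9–C5 and C9–C10 to the vinyl diazo ester 9. The forward step adds a carbene carbon across C5=C10 from the face of the C2 oxygen, which fixes C5, C9 and C10 from C2 alone.

Diazo ester 9 comes from ester 8 by diazo transfer, and 8 from alcohol 2 and acid 7 by esterification. Alcohol 2 is the reduced form of β-isophorone 1 and is the only source of absolute configuration. Acid 7 comes from the itaconate half ester 3 through 5 and 6, by reducing the conjugated acid, silylating and saponifying.

## Alternatives that were turned down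

Alternative 1: ring A is cut at C1–C10 and C4–C5, a Diels–Alder disconnection into quinone A1 (its methyl-bearing double bond becomes C5–C10) and silyloxydiene A2. A chiral Lewis acid would catalyse the cycloaddition to the cis-fused adduct A3.
- For: the suprafacial addition makes the cis fusion automatic, the catalyst sets C5 and C10 from achiral materials, and a decalin oxygenated at C2, C6, C8 and C9 is reached in one step.
- Against: the diene terminus C4 carries two methyls, so the reactive s-cis conformer is strained, and the C4–C5 bond must form next to the future quaternary C10. After A3 the tetrasubstituted C8=C9 alkene still has to be built from a ketone and an enol ether with two different carbon groups (C17 and the C11–C12 chain). Three carbonyls (C2, C6, C9) must be told apart, and C2 must be reduced to the α-alcohol without a nearby control element.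
- Comparison: it is stronger on enantiocontrol and on speed to a bicycle. The chosen route offers instead a ring B that is formed with C8=C9 in place and with C17 and C11 attached and differentiated, and a C2 oxygen of fixed configuration that also steers C5 and C10.

Alternative 2: the C5–C10 bond is cut across the ring, leading to the ten-membered dienedione A4. A chiral primary amine would form the C5 enamine of the C6 ketone, which adds across the ring to C10 of the enone and gives the cis-decalindione A5.
- For: one catalytic C–C bond closes both rings and sets C5 and C10, and A5 already holds C8=C9 with C17 and C12.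
- Against: A4 is a medium ring with a fully substituted alkene and a (Z)-trisubstituted enone, and its assembly would cost more steps than the whole path to 10. C7 is both α to the C6 carbonyl and allylic, so the enamine should form toward C7 and not toward C5. The acceptor carbon C10 is β,β-disubstituted, the hardest case for amine catalysis. A5 has two ketones to reduce, C2 without any bias.
- Comparison: it is stronger in that C12 is already present, which saves one later coupling. The chosen route offers precursors whose ring sizes (three and six) close predictably, and stereocontrol anchored on a pre-set C2.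

Alternative 3: C9–C10 and C5–C6 are cut by a tethered [2+2] photocycloaddition of the furanone ester A6 (an ester of alcohol 2), followed by retro-aldol cleavage of the four-membered ring at C6–C9 on aqueous work-up to the 1,5-diketone A7.
- For: it uses the same alcohol 2 and the same face control from the C2 ester, needs no diazo compound, no CO and no precious metal, and brings C17 oxygenated and C6 as a ketone.
- Against: the photoaddition must join a fully substituted enone carbon (C9) to C10, creating two adjacent quaternary carbons inside a cage, with the regiochemistry left to the tether. A7 is not yet ring B: C7–C8 must be closed by an aldol condensation in the presence of an acyloin (C8/C17) and an epimerisable C9, and the resulting C7=C8 enone must then be deconjugated to C8=C9.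
- Comparison: it is stronger in operational simplicity and avoids a free carbene. The chosen route offers ring B in one step (12) with the alkene in its final position, and C9 never becomes an acidic CH.

Key step: step 8

## Route

Step 1
Reactants: 1 β-isophorone (3,5,5-trimethylcyclohex-3-en-1-one)
Product: 2 (R)-3,5,5-trimethylcyclohex-3-en-1-ol
Conditions: ketoreductase (R-selective, chosen from a commercial panel), NADP+ (cat.), i-PrOH, phosphate buffer pH 7, 30 °C
Reagents that add atoms: none
Why: Biocatalytic ketone reduction with cofactor recycling by propan-2-ol; the enzyme pocket distinguishes the CH2–C(CH3)= arm from the CH2–C(CH3)2 arm and so sets C2 (R). Neutral buffer keeps the β,γ-alkene out of conjugation.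

Step 2
Reactants: 3 4-methyl hydrogen itaconate (4-methoxy-2-methylidene-4-oxobutanoic acid)
Product: 5 methyl 3-(hydroxymethyl)but-3-enoate, via mixed isobutyl carbonic anhydride 4 (not isolated)
Conditions: i-BuOCOCl, N-methylmorpholine, THF, −15 °C; then NaBH4, THF/H2O, −15 → 0 °C
Reagents that add atoms: none
Why: Mixed-anhydride activation and borohydride reduction take the acid to the primary alcohol and leave the methyl ester; hydride attacks the anhydride carbonyl faster than it adds in a conjugate sense. The hydroxy ester can close to a γ-lactone, so it is silylated at once.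

Step 3
Reactants: 5 methyl 3-(hydroxymethyl)but-3-enoate
Product: 6 methyl 3-[(tert-butyldimethylsilyloxy)methyl]but-3-enoate
Conditions: TBSCl, imidazole, DMF, 0 °C → rt
Reagents that add atoms: tert-butyldimethylsilyl chloride, CC(C)(C)[Si](C)(C)Cl
Why: Silyl ether formation on a primary alcohol; it stops lactonisation and carries C17 as an ether that survives to the last step.

Step 4
Reactants: 6 methyl 3-[(tert-butyldimethylsilyloxy)methyl]but-3-enoate
Product: 7 3-[(tert-butyldimethylsilyloxy)methyl]but-3-enoic acid
Conditions: LiOH·H2O, THF/H2O, 0 °C; then 1 M HCl to pH 4, 0 °C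
Reagents that add atoms: lithium hydroxide, [Li+].[OH-]
Why: Saponification; hydroxide attacks the unhindered methyl ester faster than it removes an α-proton at 0 °C, and the carboxylate is no longer acidic at C2, so the alkene should stay unconjugated. The primary silyl ether tolerates cold pH 4.

Step 5
Reactants: 2 (R)-3,5,5-trimethylcyclohex-3-en-1-ol; 7 3-[(tert-butyldimethylsilyloxy)methyl]but-3-enoic acid
Product: 8 (R)-3,5,5-trimethylcyclohex-3-en-1-yl 3-[(tert-butyldimethylsilyloxy)methyl]but-3-enoate
Conditions: DCC, DMAP (5 mol%), CH2Cl2, 0 °C → rt
Reagents that add atoms: none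
Why: Steglich esterification; with little DMAP at 0 °C acyl transfer should outrun ketene formation, so the β,γ-alkene stays in place. The carbinol C–O bond is not broken, so C2 is retained.

Step 6
Reactants: 8 (R)-3,5,5-trimethylcyclohex-3-en-1-yl 3-[(tert-butyldimethylsilyloxy)methyl]but-3-enoate
Product: 9 (R)-3,5,5-trimethylcyclohex-3-en-1-yl 2-diazo-3-[(tert-butyldimethylsilyloxy)methyl]but-3-enoate
Conditions: 4-AcNHC6H4SO2N3, DBU, MeCN, 0 °C
Reagents that add atoms: 4-acetamidobenzenesulfonyl azide, CC(=O)Nc1ccc(cc1)S(=O)(=O)N=[N+]=[N-]
Why: Regitz-type diazo transfer to the methylene activated by the ester and the alkene, the standard entry to vinyl diazoacetates. The product is kept cold and used promptly because vinyl diazo compounds slowly close to pyrazoles.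

Step 7
Reactants: 9 (R)-3,5,5-trimethylcyclohex-3-en-1-yl 2-diazo-3-[(tert-butyldimethylsilyloxy)methyl]but-3-enoate
Product: 10 lactone-bridged vinylcyclopropane (ring A; cyclopropane C5–C9–C10 on the α face; δ-lactone C2–O–C11(=O)–C9; C9 bears C8(=C7H2)–C17H2OTBS; H5 and 10-CH3 β)
Conditions: Rh2(OAc)4 (1 mol%), CH2Cl2, 40 °C, slow addition of 9
Reagents that add atoms: none
Why: Intramolecular cyclopropanation by a rhodium vinylcarbenoid; the three-atom tether O–C11(=O)–C9 reaches only the alkene face cis to the C2 oxygen, so C5, C9 and C10 are all set from C2. Donor/acceptor carbenoids prefer alkene addition to C–H insertion.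

Step 8
Reactants: 10 lactone-bridged vinylcyclopropane; 11 carbon monoxide
Product: 12 lactone-bridged cis-decalin enone (2α,11-lactone; C6 ketone; C8=C9; C17–OTBS; H5 and 10-CH3 β)
Conditions: [Rh(CO)2Cl]2 (5 mol%), CO (1 atm), toluene, 80 °C
Reagents that add atoms: none
Why: Carbonylative (5+1) ring expansion of a vinylcyclopropane under monovalent rhodium, a known reaction type for 1-substituted vinylcyclopropanes. The catalyst binds the C8=C7 alkene and inserts into the cyclopropane bond C9–C5 with retention, giving a σ-alkyl (C5)/π-allyl (C9–C8–C7) complex of trivalent rhodium. CO inserts into the Rh–C5 bond with retention, and reductive elimination joins acyl C6 to the unsubstituted allyl terminus C7. Ring B is thus closed by C–C reductive elimination from an acyl rhodacycle (not a Baldwin-type closure), the six-membered ring being preferred to coupling at the quaternary terminus C9. No new stereocentre is formed: C10 is untouched and C5 keeps its configuration, so H5 and the C10 methyl stay cis as on the cyclopropane. The step needs cleavage of C9–C5 and not C9–C10; C10 is quaternary and shielded by its methyl whereas C5 is tertiary, and the lactone carbonyl on C9 activates both bonds alike. β-Hydride loss from the alkyl rhodium, the usual leak to dienes, is shut off because both neighbours of C5 (C4 and C10) are quaternary. The new C8=C9 bond is conjugated with the lactone carbonyl, which should keep it from moving toward the C6 ketone.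

Step 9
Reactants: 12 lactone-bridged cis-decalin enone
Product: 13 6α-hydroxy lactone (2α,11-lactone; C8=C9; C17–OTBS; 6α-OH)
Conditions: NaBH4, CeCl3·7H2O, MeOH, −78 °C
Reagents that add atoms: none
Why: Luche 1,2-reduction. In the lactone-locked cis-decalin, ring A lies under ring B and C4 is pseudo-axial on the α face next to C6, so hydride should enter from the β face (anti to the C5–C4 bond, Felkin–Anh sense) and give the equatorial 6α-alcohol, which is also the more stable epimer. The lactone is inert, and the cold, weakly basic medium protects the β,γ-enone.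

Step 10
Reactants: 13 6α-hydroxy lactone
Product: 14 triol (2α-OH; 6α-OH; C11–OH; C8=C9; C17–OTBS)
Conditions: i-Bu2AlH (5 equiv), CH2Cl2, −78 → 0 °C; aq. potassium sodium tartrate
Reagents that add atoms: none
Why: 1,2-Reduction of the α-alkylidene lactone through the lactol to the allylic alcohol; ring opening also releases the strain between the bridge and the C4 methyl groups. Silyl ether and alkene are untouched.

Step 11
Reactants: 14 triol
Product: 15 11-bromo-2α,6α-diol (C8=C9; C17–OTBS)
Conditions: NBS, Me2S, CH2Cl2, −20 → 0 °C
Reagents that add atoms: N-bromosuccinimide, O=C1CCC(=O)N1Br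
Why: Corey–Kim bromination; only the alkoxysulfonium salt of the allylic alcohol collapses by bromide attack, and those of the secondary alcohols revert on work-up because no base is added. Allylic shift is blocked at the fully substituted C8; the bromide is used at once.

Step 12
Reactants: 15 11-bromo-2α,6α-diol
Product: 16 11-bromo-2α,6α-bis(triethylsilyl) ether (C8=C9; C17–OTBS)
Conditions: Et3SiOTf, 2,6-lutidine, CH2Cl2, −78 °C
Reagents that add atoms: triethylsilyl trifluoromethanesulfonate, CC[Si](CC)(CC)OS(=O)(=O)C(F)(F)F
Why: Silyl ether formation with a silyl triflate and a hindered, non-nucleophilic base, which also covers the hindered C6 hydroxyl. It is done before any basic organometallic meets the bromide, so the C2 oxygen cannot close back onto C11.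

Step 13
Reactants: 17 furan-3-ylmethanol
Product: 18 3-(chloromethyl)furan
Conditions: SOCl2, pyridine, Et2O, 0 °C
Reagents that add atoms: thionyl chloride, O=S(Cl)Cl
Why: Chlorination of a primary alcohol through the chlorosulfite with SN2 displacement by chloride; the labile chloride is used as an ethereal solution.

Step 14
Reactants: 16 11-bromo-2α,6α-bis(triethylsilyl) ether; 18 3-(chloromethyl)furan
Product: 20 furan (C9–C11H2–C12H2–furan-3-yl; 2α,6α-bis-OTES; C17–OTBS; C8=C9), via (furan-3-ylmethyl)magnesium chloride 19 (not isolated)
Conditions: 18, Mg, THF, 0 °C → rt; then 16, Li2CuCl4 (5 mol%), THF, −78 → 0 °C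
Reagents that add atoms: none
Why: Copper-catalysed coupling of a Grignard reagent with an allylic halide (Kochi-type). The 3-furylmethyl reagent couples at its CH2, and the bromide reacts at C11 because the SN2′ terminus C8 is fully substituted; silyl ethers are inert.

Step 15
Reactants: 20 furan
Product: 22 γ-hydroxybutenolide (C15 carbonyl; C16 hemiacetal as both epimers; silyl ethers as in 20), via furan endoperoxide 21 (not isolated)
Conditions: O2, hν (visible), tetraphenylporphyrin (cat.), i-Pr2NEt, CH2Cl2, −78 °C
Reagents that add atoms: dioxygen, O=O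
Why: Dye-sensitised photooxygenation; singlet oxygen adds [4+2] to the furan and the hindered amine removes the less hindered bridgehead proton (Kornblum–DeLaMare-type fragmentation), so the carbonyl appears at C15 and the hemiacetal at C16. At −78 °C the furan should react faster than the hindered, allylically oxygenated C8=C9 alkene; irradiation is stopped when 20 is consumed.

Step 16
Reactants: 22 γ-hydroxybutenolide
Product: 24 butenolide tris-silyl ether (2α,6α-bis-OTES; C17–OTBS), via (Z)-hydroxy carboxylate 23 (not isolated)
Conditions: NaBH4, EtOH, 0 °C; then 1 M HCl to pH 3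
Reagents that add atoms: none
Why: Borohydride reduces the open aldehyde form of the hydroxybutenolide, and the (Z)-hydroxy acid lactonises on acidification. The CH2 ends at C16 next to the substituted carbon, the carbonyl stays at C15, and the C16 stereocentre disappears.

Step 17
Reactants: 24 butenolide tris-silyl ether
Product: 25 target, 4-{2-[(4S,4aR,7S,8aS)-4,7-dihydroxy-2-(hydroxymethyl)-5,5,8a-trimethyl-3,4,4a,5,6,7,8,8a-octahydronaphthalen-1-yl]ethyl}furan-2(5H)-one (2S,5R,6S,10S in labdane locants)
Conditions: HF·pyridine, pyridine, THF, 0 °C → rt
Reagents that add atoms: none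
Why: Cleavage of all three silyl ethers by buffered hydrogen fluoride; the medium is not basic, so the butenolide is safe, and not strongly acidic, so the allylic alcohol should not ionise.

## Compound list

1 | β-isophorone (3,5,5-trimethylcyclohex-3-en-1-one) | CC1=CC(C)(C)CC(=O)C1 | starting material
2 | (R)-3,5,5-trimethylcyclohex-3-en-1-ol | CC1(C)C[C@H](O)CC(C)=C1 | intermediate
3 | 4-methyl hydrogen itaconate | COC(=O)CC(=C)C(=O)O | starting material
4 | mixed isobutyl carbonic anhydride of 3 | COC(=O)CC(=C)C(=O)OC(=O)OCC(C)C | intermediate (not isolated)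
5 | methyl 3-(hydroxymethyl)but-3-enoate | COC(=O)CC(=C)CO | intermediate
6 | methyl 3-[(tert-butyldimethylsilyloxy)methyl]but-3-enoate | COC(=O)CC(=C)CO[Si](C)(C)C(C)(C)C | intermediate
7 | 3-[(tert-butyldimethylsilyloxy)methyl]but-3-enoic acid | OC(=O)CC(=C)CO[Si](C)(C)C(C)(C)C | intermediate
8 | (R)-3,5,5-trimethylcyclohex-3-en-1-yl 3-[(tert-butyldimethylsilyloxy)methyl]but-3-enoate | CC1(C)C[C@H](OC(=O)CC(=C)CO[Si](C)(C)C(C)(C)C)CC(C)=C1 | intermediate
9 | (R)-3,5,5-trimethylcyclohex-3-en-1-yl 2-diazo-3-[(tert-butyldimethylsilyloxy)methyl]but-3-enoate | CC1(C)C[C@H](OC(=O)C(=[N+]=[N-])C(=C)CO[Si](C)(C)C(C)(C)C)CC(C)=C1 | intermediate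
10 | lactone-bridged vinylcyclopropane (cyclopropane C5–C9–C10 and lactone C2–O–C11 on the α face) | CC1(C)C[C@H](O2)C[C@@]3(C)[C@@H]1[C@@]3(C(=C)CO[Si](C)(C)C(C)(C)C)C2=O | intermediate
11 | carbon monoxide | [C-]#[O+] | starting material
12 | lactone-bridged cis-decalin enone (C6 ketone, C8=C9) | CC1(C)C[C@H](O3)C[C@]2(C)C(C3=O)=C(CO[Si](C)(C)C(C)(C)C)CC(=O)[C@H]12 | intermediate
13 | 6α-hydroxy lactone | CC1(C)C[C@H](O3)C[C@]2(C)C(C3=O)=C(CO[Si](C)(C)C(C)(C)C)C[C@H](O)[C@H]12 | intermediate
14 | triol (2α-OH, 6α-OH, C11–OH, C17–OTBS) | CC1(C)C[C@H](O)C[C@]2(C)C(CO)=C(CO[Si](C)(C)C(C)(C)C)C[C@H](O)[C@H]12 | intermediate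
15 | 11-bromo-2α,6α-diol | CC1(C)C[C@H](O)C[C@]2(C)C(CBr)=C(CO[Si](C)(C)C(C)(C)C)C[C@H](O)[C@H]12 | intermediate
16 | 11-bromo-2α,6α-bis(triethylsilyl) ether | CC1(C)C[C@H](O[Si](CC)(CC)CC)C[C@]2(C)C(CBr)=C(CO[Si](C)(C)C(C)(C)C)C[C@H](O[Si](CC)(CC)CC)[C@H]12 | intermediate
17 | furan-3-ylmethanol | OCc1ccoc1 | starting material
18 | 3-(chloromethyl)furan | ClCc1ccoc1 | intermediate
19 | (furan-3-ylmethyl)magnesium chloride | Cl[Mg]Cc1ccoc1 | intermediate (not isolated)
20 | furan (C12 attached to furan C3) | CC1(C)C[C@H](O[Si](CC)(CC)CC)C[C@]2(C)C(CCc3ccoc3)=C(CO[Si](C)(C)C(C)(C)C)C[C@H](O[Si](CC)(CC)CC)[C@H]12 | intermediate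
21 | furan 2,5-endoperoxide (bridgehead configuration not defined) | CC1(C)C[C@H](O[Si](CC)(CC)CC)C[C@]2(C)C(CCC3=CC4OOC3O4)=C(CO[Si](C)(C)C(C)(C)C)C[C@H](O[Si](CC)(CC)CC)[C@H]12 | intermediate (not isolated)
22 | γ-hydroxybutenolide (C16 epimers) | CC1(C)C[C@H](O[Si](CC)(CC)CC)C[C@]2(C)C(CCC3=CC(=O)OC3O)=C(CO[Si](C)(C)C(C)(C)C)C[C@H](O[Si](CC)(CC)CC)[C@H]12 | intermediate
23 | sodium (Z)-hydroxy carboxylate | CC1(C)C[C@H](O[Si](CC)(CC)CC)C[C@]2(C)C(CC/C(CO)=C/C(=O)[O-])=C(CO[Si](C)(C)C(C)(C)C)C[C@H](O[Si](CC)(CC)CC)[C@H]12.[Na+] | intermediate (not isolated)
24 | butenolide tris-silyl ether | CC1(C)C[C@H](O[Si](CC)(CC)CC)C[C@]2(C)C(CCC3=CC(=O)OC3)=C(CO[Si](C)(C)C(C)(C)C)C[C@H](O[Si](CC)(CC)CC)[C@H]12 | intermediate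
25 | CNP0293367.1 (2S,5R,6S,10S) | CC1(C)C[C@H](O)C[C@]2(C)C(CCC3=CC(=O)OC3)=C(CO)C[C@H](O)[C@H]12 | target

## Step count and least certain steps

Total: 17 steps. Longest linear sequence: 15 steps (3 → 25 through steps 2–12 and 14–17); from 1 it is 13 steps.

Step 8 (key step). The most likely failure is that rhodium does not insert into the crowded, cage-locked C9–C5 bond, or that the acceptor cyclopropane opens to an isomeric diene lactone before CO is taken up. The fallback takes the cage apart first and sets out from 10. Reduction with i-Bu2AlH (CH2Cl2, −78 → 0 °C) should give the diol vinylcyclopropane F1, an unstrained 1-alkyl-1-vinylcyclopropane of the kind on which the carbonylation is best known. [Rh(CO)2Cl]2 under CO (or Fe(CO)5 under irradiation and CO) should convert it into the keto diol F2. LiBH(s-Bu)3 in THF at −78 °C should then attack the now flexible ring B from the β face, because the α face carries the axial C1 methylene of ring A, and the route is rejoined at 14.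

Step 7. The carbenoid may insert into the allylic C1–H bond (five-membered lactone) or decay by dimerisation or cyclopropene formation, because the trisubstituted alkene next to C4 is hindered and the ester must sit axial to reach it. The fallback uses an acceptor/acceptor carbene under copper, which is more selective for alkenes, and introduces the methylene late; it sets out from 2. Heating 2 in toluene at 80 °C with the acyl Meldrum's acid F3 (from (tert-butyldimethylsilyloxy)acetic acid, Meldrum's acid, DCC and DMAP) should give the β-keto ester F4. Diazo transfer (4-AcNHC6H4SO2N3, Et3N, MeCN) gives the diazo keto ester F5. Cu(acac)2 in toluene at 90 °C should close the cyclopropyl keto lactone F6, and Wittig methylenation (Ph3P=CH2, THF, 0 °C) rejoins the route at 10.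

Step 9. Hydride may be delivered in part from the α face (poor facial selectivity) because the β face carries the 1,3-related C10 methyl, or the C8=C9 bond may migrate under base. The fallback reduces C6 only after the cage is open and sets out from 12. Aprotic ketalisation ((Me3SiOCH2)2, Me3SiOTf cat., CH2Cl2, −78 °C) should give the dioxolane lactone F7, i-Bu2AlH the dioxolane diol F8, and PPTS in wet acetone the keto diol F2 already met above. LiBH(s-Bu)3 at −78 °C, attacking equatorially from the β face, then returns the route to 14.

Step 1. The enzyme may discriminate the two CH2 arms poorly (low enantiomeric purity), or 1 may isomerise to the conjugated enone during incubation. The fallback replaces asymmetric reduction by resolution and sets out from 1. NaBH4/CeCl3·7H2O in MeOH at 0 °C gives the racemic alcohol F9. Esterification with (S)-2-methoxy-2-phenylacetic acid (DCC, DMAP) gives the ester F10 of the R alcohol and the ester F11 of the S alcohol, which are separated by chromatography or crystallisation. LiOH in THF/H2O cleaves F10 and returns the route to 2; the same esters allow the configuration to be assigned.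

Step 15. Singlet oxygen may undergo an ene reaction at the C8=C9 alkene (over-oxidation), or regiocontrol may be lost in the peroxide fragmentation. The fallback builds the butenolide without an oxidation of the alkene-bearing core and sets out from 16. The N,N-dimethylhydrazone F12 of 1-(4-methoxybenzyloxy)propan-2-one, lithiated at its methyl group with LDA (THF, −78 °C), should alkylate 16 to the hydrazone F13. Aqueous oxalic acid frees the ketone F14, and DDQ (CH2Cl2, pH 7 buffer) removes the 4-methoxybenzyl group to give the hydroxy ketone F15. Ph3P=C=C=O (Bestmann ylide) in toluene at 80 °C acylates the hydroxyl and closes the ring by intramolecular Wittig reaction, rejoining the route at 24.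

## Further compounds

F1 | step 8 | diol vinylcyclopropane (2α-OH; C9 bears CH2OH and the silyloxymethyl vinyl group) | CC1(C)C[C@H](O)C[C@@]2(C)[C@@H]1[C@]2(CO)C(=C)CO[Si](C)(C)C(C)(C)C
F2 | step 8 | keto diol (C6 ketone; 2α-OH; C11–OH; C17–OTBS) | CC1(C)C[C@H](O)C[C@]2(C)C(CO)=C(CO[Si](C)(C)C(C)(C)C)CC(=O)[C@H]12
F3 | step 7 | 5-[(tert-butyldimethylsilyloxy)acetyl]-2,2-dimethyl-1,3-dioxane-4,6-dione | CC1(C)OC(=O)C(C(=O)CO[Si](C)(C)C(C)(C)C)C(=O)O1
F4 | step 7 | (R)-3,5,5-trimethylcyclohex-3-en-1-yl 4-(tert-butyldimethylsilyloxy)-3-oxobutanoate | CC1(C)C[C@H](OC(=O)CC(=O)CO[Si](C)(C)C(C)(C)C)CC(C)=C1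
F5 | step 7 | (R)-3,5,5-trimethylcyclohex-3-en-1-yl 2-diazo-4-(tert-butyldimethylsilyloxy)-3-oxobutanoate | CC1(C)C[C@H](OC(=O)C(=[N+]=[N-])C(=O)CO[Si](C)(C)C(C)(C)C)CC(C)=C1
F6 | step 7 | cyclopropyl keto lactone (as 10 with C8 as ketone) | CC1(C)C[C@H](O2)C[C@@]3(C)[C@@H]1[C@@]3(C(=O)CO[Si](C)(C)C(C)(C)C)C2=O
F7 | step 9 | C6 dioxolane of 12 | CC1(C)C[C@H](O3)C[C@]2(C)C(C3=O)=C(CO[Si](C)(C)C(C)(C)C)CC4(OCCO4)[C@H]12
F8 | step 9 | C6 dioxolane diol | CC1(C)C[C@H](O)C[C@]2(C)C(CO)=C(CO[Si](C)(C)C(C)(C)C)CC3(OCCO3)[C@H]12
F9 | step 1 | racemic 3,5,5-trimethylcyclohex-3-en-1-ol | CC1(C)CC(O)CC(C)=C1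
F10 | step 1 | (R)-3,5,5-trimethylcyclohex-3-en-1-yl (S)-2-methoxy-2-phenylacetate | CC1(C)C[C@H](OC(=O)[C@@H](OC)c2ccccc2)CC(C)=C1
F11 | step 1 | (S)-3,5,5-trimethylcyclohex-3-en-1-yl (S)-2-methoxy-2-phenylacetate | CC1(C)C[C@@H](OC(=O)[C@@H](OC)c2ccccc2)CC(C)=C1
F12 | step 15 | 1-(4-methoxybenzyloxy)propan-2-one N,N-dimethylhydrazone | CC(COCc1ccc(OC)cc1)=NN(C)C
F13 | step 15 | C11-alkylated hydrazone | CC1(C)C[C@H](O[Si](CC)(CC)CC)C[C@]2(C)C(CCC(COCc3ccc(OC)cc3)=NN(C)C)=C(CO[Si](C)(C)C(C)(C)C)C[C@H](O[Si](CC)(CC)CC)[C@H]12
F14 | step 15 | C13 ketone with C16 4-methoxybenzyl ether | CC1(C)C[C@H](O[Si](CC)(CC)CC)C[C@]2(C)C(CCC(=O)COCc3ccc(OC)cc3)=C(CO[Si](C)(C)C(C)(C)C)C[C@H](O[Si](CC)(CC)CC)[C@H]12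
F15 | step 15 | C13 ketone with C16 hydroxyl | CC1(C)C[C@H](O[Si](CC)(CC)CC)C[C@]2(C)C(CCC(=O)CO)=C(CO[Si](C)(C)C(C)(C)C)C[C@H](O[Si](CC)(CC)CC)[C@H]12
A1 | alternative 1 | 2-methoxy-6-methyl-1,4-benzoquinone | COC1=CC(=O)C=C(C)C1=O
A2 | alternative 1 | 4-methyl-2-(triisopropylsilyloxy)penta-1,3-diene | C=C(O[Si](C(C)C)(C(C)C)C(C)C)C=C(C)C
A3 | alternative 1 | cis-fused Diels–Alder adduct | CC1(C)C=C(O[Si](C(C)C)(C(C)C)C(C)C)C[C@]2(C)C(=O)C(OC)=CC(=O)[C@H]12
A4 | alternative 2 | 3,9,9-trimethyl-4-[2-(tert-butyldimethylsilyloxy)ethyl]-5-[(tert-butyldimethylsilyloxy)methyl]cyclodeca-2,4-diene-1,7-dione (both ring alkenes cis in the ring) | O=C1/C=C(C)\C(CCO[Si](C)(C)C(C)(C)C)=C(CO[Si](C)(C)C(C)(C)C)/CC(=O)CC(C)(C)C1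
A5 | alternative 2 | cis-decalin-2,6-dione with C8=C9 | CC1(C)CC(=O)C[C@]2(C)C(CCO[Si](C)(C)C(C)(C)C)=C(CO[Si](C)(C)C(C)(C)C)CC(=O)[C@H]12
A6 | alternative 3 | (R)-3,5,5-trimethylcyclohex-3-en-1-yl 2-methyl-4-oxo-4,5-dihydrofuran-3-carboxylate | CC1(C)C[C@H](OC(=O)C2=C(C)OCC2=O)CC(C)=C1
A7 | alternative 3 | bridged δ-lactone 1,5-diketone (one C9 epimer) | CC1(C)C[C@H](O2)C[C@](C)([C@H](C(=O)CO)C2=O)[C@@H]1C(C)=O
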